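**Retrosynthetic overview**

1. Locants: C7 is the CH2O carbon on C1, C1=C2 is the ring alkene, C3–C6 are the oxygenated ring carbons, and On is the oxygen on Cn. The route rests on the cis C5–O/C6–O diol next to the substituted alkene carbon C1 of the single carbocycle, which is the ortho,meta cis-diol that an arene dioxygenase leaves on a monosubstituted benzene.
2. 15 ⇐ acetonide hydrolysis of 14 ⇐ benzoylation of O5 and then O7, with O5 exposed alone by a temporary six-membered O6,O7-silylene on triol 8.
3. 8 ⇐ ester reduction and desilylation of 5 ⇐ 3,4-acetonide of diol 4 ⇐ OsO4 cis-dihydroxylation of C3=C4 of the bis-silylated diene 3, anti to O5/O6.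
4. 3 ⇐ diene diol 2 ⇐ ethyl benzoate 1 by enzymatic cis-dihydroxylation. The carbocycle is the benzene ring of 1; the only rings made are protecting-group rings (dioxolane, then dioxasilinane).

Key step: step 1

Remark: the (5S,6R) configuration of 2 is the one the target needs. The descriptor at C5 changes along the route only because substituent priorities change; the centre is never inverted.

**Route**

Step 1
Reactants: 1 ethyl benzoate
Product: 2 ethyl (5S,6R)-5,6-dihydroxycyclohexa-1,3-diene-1-carboxylate
Conditions: E. coli JM109(pDTG601A) whole cells expressing toluene dioxygenase (IPTG-induced), glucose feed, aerated mineral medium, pH 6.8–7.0, 30–35 °C; centrifuge, extract the broth with base-washed EtOAc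
Reagents that add atoms: dioxygen, O=O
Why: Toluene dioxygenase is a Rieske non-heme iron dioxygenase: NADH-derived electrons pass through the reductase and ferredoxin to the [2Fe-2S] cluster and on to the mononuclear iron centre, where O2 binds at divalent iron and is reduced to a trivalent iron (hydro)peroxo species that transfers both oxygen atoms to the same face of the C5–C6 (meta–ortho) edge of the arene, forming the C5–O and C6–O bonds. The closest known reaction type is the microbial arene cis-dihydroxylation of benzoate esters by this same enzyme, so the step applies established chemistry, and no ring is closed. Both new stereocentres, C5 (S) and C6 (R), are set by the enzyme active site, which also fixes the ortho,meta regiochemistry by the way it docks a monosubstituted benzene over the iron. The selectivity needed is one regiochemistry and one enantiotopic face, and both are catalyst-controlled, not substrate-controlled. The ester substituent slows dehydrative rearomatisation and the recombinant host lacks the cis-diol dehydrogenase, so 2 should accumulate in the broth.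

Step 2
Reactants: 2 ethyl (5S,6R)-5,6-dihydroxycyclohexa-1,3-diene-1-carboxylate
Product: 3 ethyl (5S,6R)-5,6-bis[(tert-butyldimethylsilyl)oxy]cyclohexa-1,3-diene-1-carboxylate
Conditions: TBSOTf (2.5 equiv), 2,6-lutidine (4 equiv), CH2Cl2, −78 → 0 °C; use 3 promptly
Reagents that add atoms: tert-butyldimethylsilyl trifluoromethanesulfonate, CC(C)(C)[Si](C)(C)OS(=O)(=O)C(F)(F)F
Why: O-Silylation with a silyl triflate and a hindered pyridine base caps both secondary allylic hydroxyls without the acid that would dehydrate the diene diol to a phenol, touches no stereocentre, and is chosen over an acetonide so that the O5/O6 protection can later be removed by fluoride while a 3,4-acetonide stays.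

Step 3
Reactants: 3 ethyl (5S,6R)-5,6-bis[(tert-butyldimethylsilyl)oxy]cyclohexa-1,3-diene-1-carboxylate
Product: 4 ethyl (3R,4R,5S,6R)-5,6-bis[(tert-butyldimethylsilyl)oxy]-3,4-dihydroxycyclohex-1-ene-1-carboxylate
Conditions: OsO4 (3 mol %), NMO (1.5 equiv), acetone/H2O (5:1), 0 °C → rt
Reagents that add atoms: osmium tetroxide, O=[Os](=O)(=O)=O; N-methylmorpholine N-oxide, C[N+]1([O-])CCOCC1; water, O
Why: Upjohn cis-dihydroxylation: OsO4 (octavalent osmium) adds by suprafacial [3+2] cycloaddition to the electron-richer C3=C4 alkene (C1=C2 is deactivated by the conjugated ester) from the face opposite the two silyloxy groups, which sets C3 and C4 with O3 and O4 cis to each other and trans to O5.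

Step 4
Reactants: 4 ethyl (3R,4R,5S,6R)-5,6-bis[(tert-butyldimethylsilyl)oxy]-3,4-dihydroxycyclohex-1-ene-1-carboxylate
Product: 5 ethyl (3R,4R,5S,6R)-5,6-bis[(tert-butyldimethylsilyl)oxy]-3,4-(isopropylidenedioxy)cyclohex-1-ene-1-carboxylate
Conditions: 2,2-dimethoxypropane, PPTS (cat.), acetone, rt
Reagents that add atoms: 2,2-dimethoxypropane, COC(C)(C)OC
Why: Acid-catalysed transacetalisation closes a cis-fused dioxolane on the only diol present, and catalytic PPTS under anhydrous conditions should leave the secondary TBS ethers intact.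

Step 5
Reactants: 5 ethyl (3R,4R,5S,6R)-5,6-bis[(tert-butyldimethylsilyl)oxy]-3,4-(isopropylidenedioxy)cyclohex-1-ene-1-carboxylate
Product: 7 [(3R,4R,5S,6R)-5,6-bis[(tert-butyldimethylsilyl)oxy]-3,4-(isopropylidenedioxy)cyclohex-1-en-1-yl]methanol, via aldehyde 6 (not isolated)
Conditions: iBu2AlH (2.5 equiv), CH2Cl2, −78 → −20 °C; aq. Rochelle salt
Reagents that add atoms: none
Why: DIBAL reduction of the α,β-unsaturated ester proceeds by 1,2-hydride addition through the aldehyde to the allylic alcohol, with the silyl ethers and the acetonide inert to the hydride and no stereocentre involved.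

Step 6
Reactants: 7 [(3R,4R,5S,6R)-5,6-bis[(tert-butyldimethylsilyl)oxy]-3,4-(isopropylidenedioxy)cyclohex-1-en-1-yl]methanol
Product: 8 [(3R,4S,5R,6R)-5,6-dihydroxy-3,4-(isopropylidenedioxy)cyclohex-1-en-1-yl]methanol
Conditions: TBAF (3 equiv), THF, 0 °C → rt
Reagents that add atoms: none
Why: Fluoride-mediated desilylation cleaves both Si–O bonds, driven by the strong Si–F bond, while the acetonide is stable to the basic fluoride medium.

Step 7
Reactants: 8 [(3R,4S,5R,6R)-5,6-dihydroxy-3,4-(isopropylidenedioxy)cyclohex-1-en-1-yl]methanol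
Product: 10 (3R,4S,5S,6R)-6,7-O-(di-tert-butylsilanediyl)-3,4-O-isopropylidene-1-(hydroxymethyl)cyclohex-1-ene-3,4,5,6-tetrol, via silyl triflate 9 (not isolated)
Conditions: tBu2Si(OTf)2 (1.05 equiv), 2,6-lutidine (3 equiv), CH2Cl2, −40 → 0 °C
Reagents that add atoms: di-tert-butylsilyl bis(trifluoromethanesulfonate), CC(C)(C)[Si](OS(=O)(=O)C(F)(F)F)(OS(=O)(=O)C(F)(F)F)C(C)(C)C
Why: Cyclic silylene formation from a 1,3-diol: the primary O7 should be silylated first and the remaining Si–OTf then closes onto O6 through a six-membered 1,3,2-dioxasilinane (closure onto O5 would need a seven-membered ring), leaving O5–H as the only free hydroxyl.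

Step 8
Reactants: 10 (3R,4S,5S,6R)-6,7-O-(di-tert-butylsilanediyl)-3,4-O-isopropylidene-1-(hydroxymethyl)cyclohex-1-ene-3,4,5,6-tetrol; 11 benzoyl chloride
Product: 12 (3R,4R,5S,6R)-5-O-benzoyl-6,7-O-(di-tert-butylsilanediyl)-3,4-O-isopropylidene-1-(hydroxymethyl)cyclohex-1-ene-3,4,5,6-tetrol
Conditions: BzCl (1.5 equiv), pyridine, DMAP (cat.), CH2Cl2, 0 °C → rt
Reagents that add atoms: benzoyl chloride (11), O=C(Cl)c1ccccc1
Why: DMAP-catalysed acylation (nucleophilic catalysis) of the single free secondary hydroxyl installs the O5 benzoate with retention at C5, since only the O–H bond reacts.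

Step 9
Reactants: 12 (3R,4R,5S,6R)-5-O-benzoyl-6,7-O-(di-tert-butylsilanediyl)-3,4-O-isopropylidene-1-(hydroxymethyl)cyclohex-1-ene-3,4,5,6-tetrol
Product: 13 (3R,4R,5R,6R)-5-O-benzoyl-3,4-O-isopropylidene-1-(hydroxymethyl)cyclohex-1-ene-3,4,5,6-tetrol
Conditions: HF·pyridine, pyridine/THF, 0 °C
Reagents that add atoms: none
Why: Fluoride cleavage of the silylene with pyridine-buffered HF frees O6 and O7 under mildly acidic conditions that spare the acetonide and the benzoate and should not promote O5-to-O6 benzoyl migration.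

Step 10
Reactants: 13 (3R,4R,5R,6R)-5-O-benzoyl-3,4-O-isopropylidene-1-(hydroxymethyl)cyclohex-1-ene-3,4,5,6-tetrol; 11 benzoyl chloride
Product: 14 (3R,4R,5R,6R)-5,7-di-O-benzoyl-3,4-O-isopropylidene-1-(hydroxymethyl)cyclohex-1-ene-3,4,5,6-tetrol
Conditions: BzCl (1.05 equiv), 2,4,6-collidine, CH2Cl2, −40 → −10 °C
Reagents that add atoms: benzoyl chloride (11), O=C(Cl)c1ccccc1
Why: Kinetically controlled acylation with a weak, hindered base at low temperature should benzoylate the unhindered primary allylic O7 well before the secondary O6, which is flanked by C1 and the C5 benzoate.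

Step 11
Reactants: 14 (3R,4R,5R,6R)-5,7-di-O-benzoyl-3,4-O-isopropylidene-1-(hydroxymethyl)cyclohex-1-ene-3,4,5,6-tetrol
Product: 15 [(3R,4R,5R,6R)-5-(benzoyloxy)-3,4,6-trihydroxycyclohex-1-en-1-yl]methyl benzoate
Conditions: TFA/H2O (4:1), 0 °C → rt
Reagents that add atoms: none
Why: Acid-catalysed acetal hydrolysis removes the isopropylidene group, while benzoate esters are stable to cold aqueous TFA and acyl migration is slow under acid, so O3–H and O4–H are revealed without touching C3–C6.

**Compound list**

1 | ethyl benzoate | CCOC(=O)c1ccccc1 | starting material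
2 | ethyl (5S,6R)-5,6-dihydroxycyclohexa-1,3-diene-1-carboxylate | CCOC(=O)C1=CC=C[C@H](O)[C@@H]1O | intermediate
3 | ethyl (5S,6R)-5,6-bis[(tert-butyldimethylsilyl)oxy]cyclohexa-1,3-diene-1-carboxylate | CCOC(=O)C1=CC=C[C@H](O[Si](C)(C)C(C)(C)C)[C@@H]1O[Si](C)(C)C(C)(C)C | intermediate
4 | ethyl (3R,4R,5S,6R)-5,6-bis[(tert-butyldimethylsilyl)oxy]-3,4-dihydroxycyclohex-1-ene-1-carboxylate | CCOC(=O)C1=C[C@@H](O)[C@@H](O)[C@H](O[Si](C)(C)C(C)(C)C)[C@@H]1O[Si](C)(C)C(C)(C)C | intermediate
5 | ethyl (3R,4R,5S,6R)-5,6-bis[(tert-butyldimethylsilyl)oxy]-3,4-(isopropylidenedioxy)cyclohex-1-ene-1-carboxylate | CCOC(=O)C1=C[C@@H](OC(C)(C)O2)[C@@H]2[C@H](O[Si](C)(C)C(C)(C)C)[C@@H]1O[Si](C)(C)C(C)(C)C | intermediate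
6 | (3R,4R,5S,6R)-5,6-bis[(tert-butyldimethylsilyl)oxy]-3,4-(isopropylidenedioxy)cyclohex-1-ene-1-carbaldehyde | O=CC1=C[C@@H](OC(C)(C)O2)[C@@H]2[C@H](O[Si](C)(C)C(C)(C)C)[C@@H]1O[Si](C)(C)C(C)(C)C | intermediate (not isolated)
7 | [(3R,4R,5S,6R)-5,6-bis[(tert-butyldimethylsilyl)oxy]-3,4-(isopropylidenedioxy)cyclohex-1-en-1-yl]methanol | OCC1=C[C@@H](OC(C)(C)O2)[C@@H]2[C@H](O[Si](C)(C)C(C)(C)C)[C@@H]1O[Si](C)(C)C(C)(C)C | intermediate
8 | [(3R,4S,5R,6R)-5,6-dihydroxy-3,4-(isopropylidenedioxy)cyclohex-1-en-1-yl]methanol | OCC1=C[C@@H](OC(C)(C)O2)[C@@H]2[C@H](O)[C@@H]1O | intermediate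
9 | di-tert-butyl{[(3R,4S,5R,6R)-5,6-dihydroxy-3,4-(isopropylidenedioxy)cyclohex-1-en-1-yl]methoxy}silyl trifluoromethanesulfonate | CC(C)(C)[Si](OCC1=C[C@@H](OC(C)(C)O2)[C@@H]2[C@H](O)[C@@H]1O)(OS(=O)(=O)C(F)(F)F)C(C)(C)C | intermediate (not isolated)
10 | (3R,4S,5S,6R)-6,7-O-(di-tert-butylsilanediyl)-3,4-O-isopropylidene-1-(hydroxymethyl)cyclohex-1-ene-3,4,5,6-tetrol (O5–H free) | CC(C)(C)[Si]3(C(C)(C)C)OCC1=C[C@@H](OC(C)(C)O2)[C@@H]2[C@H](O)[C@@H]1O3 | intermediate
11 | benzoyl chloride | O=C(Cl)c1ccccc1 | starting material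
12 | (3R,4R,5S,6R)-5-O-benzoyl-6,7-O-(di-tert-butylsilanediyl)-3,4-O-isopropylidene-1-(hydroxymethyl)cyclohex-1-ene-3,4,5,6-tetrol | CC(C)(C)[Si]3(C(C)(C)C)OCC1=C[C@@H](OC(C)(C)O2)[C@@H]2[C@H](OC(=O)c4ccccc4)[C@@H]1O3 | intermediate
13 | (3R,4R,5R,6R)-5-O-benzoyl-3,4-O-isopropylidene-1-(hydroxymethyl)cyclohex-1-ene-3,4,5,6-tetrol (O6–H and O7–H free) | OCC1=C[C@@H](OC(C)(C)O2)[C@@H]2[C@H](OC(=O)c3ccccc3)[C@@H]1O | intermediate
14 | (3R,4R,5R,6R)-5,7-di-O-benzoyl-3,4-O-isopropylidene-1-(hydroxymethyl)cyclohex-1-ene-3,4,5,6-tetrol (O6–H free) | O=C(OCC1=C[C@@H](OC(C)(C)O2)[C@@H]2[C@H](OC(=O)c3ccccc3)[C@@H]1O)c1ccccc1 | intermediate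
15 | [(3R,4R,5R,6R)-5-(benzoyloxy)-3,4,6-trihydroxycyclohex-1-en-1-yl]methyl benzoate | O=C(OCC1=C[C@@H](O)[C@@H](O)[C@H](OC(=O)c2ccccc2)[C@@H]1O)c1ccccc1 | target

**Step count**

Total steps: 11. Longest linear sequence: 11 steps (1 → 15); benzoyl chloride 11 enters at steps 8 and 10.

**Steps most likely to fail**

Step 1. The fermentation may deliver too little 2 because the ester is toxic to the cells or is turned over slowly, and 2 may dehydrate back to an arene during extraction. The fallback brings the ester carbon in by palladium-catalysed carbonylation instead of carrying it through the enzyme. No numbered compound can serve as its origin, since the failing step is the first and 1 has no chemical dearomatisation of this kind. It therefore sets out from commercial (1S,2S)-3-bromocyclohexa-3,5-diene-1,2-diol F1 in place of 1. Bis-silylation (TBSOTf, 2,6-lutidine, CH2Cl2, −78 → 0 °C) should give (1S,2S)-3-bromocyclohexa-3,5-diene-1,2-diol bis(tert-butyldimethylsilyl) ether F2. Ethoxycarbonylation of its vinyl bromide (palladium diacetate Pd(OAc)2, PPh3, CO 1 atm, EtOH, Et3N, DMF, 60 °C) should then give 3, where the fallback rejoins the route.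

Step 7. The silyl ditriflate may close non-regioselectively (a five-membered ring across O5/O6) or silylate two molecules instead of bridging O6 and O7. The fallback sets out from 8 and replaces the silylene by a kinetic acetal. 2-Methoxypropene (PPTS cat., DMF, 0 °C) should take the primary O7 first and close a six-membered dioxane onto O6, giving (3R,4S,5R,6R)-3,4:6,7-di-O-isopropylidene-1-(hydroxymethyl)cyclohex-1-ene-3,4,5,6-tetrol F3. Benzoylation of its free O5 with 11 (pyridine, DMAP cat., CH2Cl2) should give (3R,4R,5R,6R)-5-O-benzoyl-3,4:6,7-di-O-isopropylidene-1-(hydroxymethyl)cyclohex-1-ene-3,4,5,6-tetrol F4. The more labile six-membered acetal is then hydrolysed selectively beside the cis-fused dioxolane (60% aq. AcOH, rt), which returns the material to the route at 13.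

Step 10. Chemoselectivity may be lost through over-acylation of O6 or base-promoted benzoyl migration from O5 to O6. The fallback sets out from 13 and reverses the polarity of the bond formation by making C7 the electrophile. Mitsunobu esterification (PhCO2H, PPh3, DIAD, THF, 0 °C) should activate only the unhindered primary allylic alcohol as its alkoxyphosphonium ion, which benzoate displaces at C7. This comes back to the route at 14 and makes no new compound (F0).

**Further compounds**

F1 | step 1 | (1S,2S)-3-bromocyclohexa-3,5-diene-1,2-diol | BrC1=CC=C[C@H](O)[C@@H]1O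
F2 | step 1 | (1S,2S)-3-bromocyclohexa-3,5-diene-1,2-diol bis(tert-butyldimethylsilyl) ether | BrC1=CC=C[C@H](O[Si](C)(C)C(C)(C)C)[C@@H]1O[Si](C)(C)C(C)(C)C
F3 | step 7 | (3R,4S,5R,6R)-3,4:6,7-di-O-isopropylidene-1-(hydroxymethyl)cyclohex-1-ene-3,4,5,6-tetrol | CC3(C)OCC1=C[C@@H](OC(C)(C)O2)[C@@H]2[C@H](O)[C@@H]1O3
F4 | step 7 | (3R,4R,5R,6R)-5-O-benzoyl-3,4:6,7-di-O-isopropylidene-1-(hydroxymethyl)cyclohex-1-ene-3,4,5,6-tetrol | CC3(C)OCC1=C[C@@H](OC(C)(C)O2)[C@@H]2[C@H](OC(=O)c4ccccc4)[C@@H]1O3
F0 | step 10 | none | none
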